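The target you find at the end of a run is a leftover, what has survived its slow slide into over-reaction product. So before I trust your hunch that piling in starting material pays, I want to count turnovers of that slide. Here are the flasks and your questions.

| setting | Sunday's | Friday's | Thursday's | Monday's | Tuesday's |
|---|---|---|---|---|---|
| starting material | 0.20 M | 0.40 M | 0.80 M | 1.5 M | 3.0 M |
| reagent | 0.800 M | 0.800 M | 0.800 M | 0.800 M | 0.800 M |
| second substrate | 0.0800 M | 0.0800 M | 0.0800 M | 0.0800 M | 0.0800 M |
| catalyst | 27 mM | 27 mM | 27 mM | 27 mM | 27 mM |
| time | 12 h | 12 h | 12 h | 12 h | 12 h |

    target → over-reaction product (k1 = 3.5 × 10⁻⁵ s⁻¹)
    starting material + reagent + catalyst → catalyst + target (k2 = 0.0077 M⁻² s⁻¹)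
    second substrate + reagent + catalyst → catalyst + second product (k3 = 0.014 M⁻² s⁻¹)

- "hardly changes" means that all values lie within two and a half points (for a concentration: within two and a half percent of the largest)
- run time (Sunday's): 12 h

* [target] at the end for Sunday's, Friday's, Thursday's, Monday's, Tuesday's, in this order
* the shape of the row from first to last (rises, then falls / falls all the way / falls, then rises / hardly changes / rises all the way)

A molecule of target lasts 7.94 h on average, so a run of 12 h holds 1.51 such lifetimes. I carry this count of target lifetimes in the run into the reckonings below. Target made at the very start keeps e to the minus that count, a share of 22.0%.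

In Sunday's flask, starting material has a half-life of 1.2 h by its own step at the charged concentrations, shorter than the lifetime of target. So I treat the target as born one such half-life into the run and let it age for the rest of the run, which by this reckoning leaves 0.0510 M.

In Tuesday's flask, 3.0 M of starting material faces 0.800 M of reagent, so reagent is the limiting reagent. Its half-life by the target-making step, with starting material and catalyst as charged, is 0.309 h, again shorter than the lifetime. Setting aside what the second substrate takes and treating the whole reagent charge as target born at the start gives 0.176 M.

Between those ends I have no hand figure. I expect a rise, a top near equal charges of starting material and reagent, then a sag.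

The forecast gives 0.059 M, 0.121 M, 0.206 M, 0.193 M and 0.181 M, a row that rises, then falls. Its ground for the far end is that “richer feeds that use up the reagent sooner leave slightly less at the end”. My two figures sit lower than its two ends.

The flasks gave 0.0588 M, 0.121 M, 0.207 M, 0.193 M and 0.180 M, a row that rises, then falls, with the turn read at 0.92 M. In Tuesday's flask at 6.00 h, reagent stood at 0% of its own charge and target at 12.8% of the starting material charged. The 6.00 h still to run are 0.756 target lifetimes, so target keeps 47.0% of itself, which comes to 6.02% of the starting material charged. Tuesday's flask at 12.0 h holds target at 6.01% of the starting material charged.

All constants were drawn at random within sensible limits.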